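The 28-membered ring holds an α-acyloxy carboxamide: lactone oxygen, propyl-bearing carbon, amide carbonyl carbon and lactam nitrogen are four consecutive ring atoms. That is the retron of a Passerini reaction, so the ring is closed last at the bond between the amide carbonyl carbon and the propyl-bearing carbon. An open-chain ω-isocyano carboxylic acid (complete diene, triol as silyl ethers) reacts with butanal under chiral phosphoric acid catalysis; one operation makes this C–C bond, the lactone, the lactam and the last stereocentre. The isocyano acid arises from a Julia–Kocienski union of a C1–C14 sulfone ester with a C15–C24 azido enal (numbering from the carboxyl carbon).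

Key step: step 23

Assumption: the sense of induction of the two catalyst-controlled steps (step 3 with (DHQD)2AQN, step 23 with (R)-TRIP) is taken as written; the pseudo-enantiomeric or antipodal catalyst would be used if the opposite sense were found.

**Sulfone fragment (C1–C14)**

Step 1
Reactants: 1 (S)-3-bromo-2-methylpropan-1-ol
Product: 2 (S)-(3-bromo-2-methylpropoxy)(tert-butyl)dimethylsilane
Conditions: TBSCl, imidazole, CH2Cl2, 0 °C → rt
Reagents that add atoms: tert-butyldimethylsilyl chloride, CC(C)(C)[Si](C)(C)Cl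
Why: Imidazole-assisted silylation of a primary alcohol; the stereocentre is not touched.

Step 2
Reactants: 2 (S)-(3-bromo-2-methylpropoxy)(tert-butyl)dimethylsilane; 3 1,6-dibromohexane
Product: 5 (R)-[(9-bromo-2-methylnonyl)oxy](tert-butyl)dimethylsilane, via alkylmagnesium bromide 4 (not isolated)
Conditions: Mg, THF, reflux; then 3 (4 equiv), Li2CuCl4 (3 mol%), THF, −10 → 0 °C
Reagents that add atoms: none
Why: Copper-catalysed alkyl–alkyl coupling of a Grignard reagent with a primary bromide (Kochi–Tamura type); the excess of dibromide secures monosubstitution, and the stereocentre β to magnesium is a spectator.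

Step 3
Reactants: 6 meso-(3R,5S)-3,5-dimethyloxane-2,6-dione (cis-2,4-dimethylglutaric anhydride)
Product: 7 (2R,4S)-5-methoxy-2,4-dimethyl-5-oxopentanoic acid
Conditions: (DHQD)2AQN (30 mol%), MeOH (10 equiv), Et2O, −40 °C
Reagents that add atoms: methanol, CO
Why: Alkaloid-catalysed desymmetrizing methanolysis of a meso anhydride (general-base catalysis); the catalyst selects one of the two mirror-related carbonyl groups and so fixes both methyl-bearing centres of the syn pair at once.

Step 4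
Reactants: 7 (2R,4S)-5-methoxy-2,4-dimethyl-5-oxopentanoic acid
Product: 8 methyl (2S,4R)-5-hydroxy-2,4-dimethylpentanoate
Conditions: BH3·SMe2, THF, 0 °C → rt; crude product used directly
Reagents that add atoms: none
Why: Borane reduces the free carboxylic acid (through the acyloxyborane) much faster than the methyl ester, so the termini are differentiated without touching the α-centres.

Step 5
Reactants: 8 methyl (2S,4R)-5-hydroxy-2,4-dimethylpentanoate
Product: 9 methyl (2S,4R)-5-iodo-2,4-dimethylpentanoate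
Conditions: I2, PPh3, imidazole, CH2Cl2, 0 °C
Reagents that add atoms: iodine, II
Why: Appel-type iodination (Garegg–Samuelsson conditions) by SN2 displacement of the oxyphosphonium ion at the primary carbon; no stereocentre reacts.

Step 6
Reactants: 9 methyl (2S,4R)-5-iodo-2,4-dimethylpentanoate; 5 (R)-[(9-bromo-2-methylnonyl)oxy](tert-butyl)dimethylsilane
Product: 11 methyl (2S,4S,13R)-14-[(tert-butyldimethylsilyl)oxy]-2,4,13-trimethyltetradecanoate, via alkylzinc iodide 10 (not isolated)
Conditions: Zn dust (activated with TMSCl and 1,2-dibromoethane), THF, 40 °C; then 5, Pd2(dba)3 (2 mol%), tricyclopentylphosphine (8 mol%), N-methylimidazole, THF/NMP, 80 °C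
Reagents that add atoms: none
Why: Negishi alkyl–alkyl cross-coupling: zinc insertion tolerates the ester, and the electron-rich trialkylphosphine–palladium catalyst should couple the unactivated primary bromide faster than β-hydride elimination; all stereocentres are spectators.

Step 7
Reactants: 11 methyl (2S,4S,13R)-14-[(tert-butyldimethylsilyl)oxy]-2,4,13-trimethyltetradecanoate
Product: 12 methyl (2S,4S,13R)-14-hydroxy-2,4,13-trimethyltetradecanoate
Conditions: camphorsulfonic acid (10 mol%), MeOH/CH2Cl2, 0 °C → rt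
Reagents that add atoms: none
Why: Acid-catalysed methanolysis cleaves the primary silyl ether and cannot change the methyl ester, which carries the same alkoxy group as the solvent.

Step 8
Reactants: 12 methyl (2S,4S,13R)-14-hydroxy-2,4,13-trimethyltetradecanoate
Product: 13 methyl (2S,4S,13R)-2,4,13-trimethyl-14-[(1-phenyl-1H-tetrazol-5-yl)sulfanyl]tetradecanoate
Conditions: 1-phenyl-1H-tetrazole-5-thiol, PPh3, DIAD, THF, 0 °C → rt
Reagents that add atoms: 1-phenyl-1H-tetrazole-5-thiol, Sc1nnnn1-c1ccccc1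
Why: Mitsunobu thioetherification of the primary alcohol by the acidic heteroaryl thiol; the neighbouring stereocentre is not at the reacting carbon.

Step 9
Reactants: 13 methyl (2S,4S,13R)-2,4,13-trimethyl-14-[(1-phenyl-1H-tetrazol-5-yl)sulfanyl]tetradecanoate
Product: 14 methyl (2S,4S,13R)-2,4,13-trimethyl-14-[(1-phenyl-1H-tetrazol-5-yl)sulfonyl]tetradecanoate
Conditions: (NH4)6Mo7O24·4H2O (10 mol%), 30% H2O2, EtOH, 0 °C → rt
Reagents that add atoms: hydrogen peroxide, OO
Why: Molybdate-catalysed peroxide oxidation of the sulfide to the sulfone, the standard entry to Julia–Kocienski reagents; nothing else in the molecule is oxidizable.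

**Azido enal fragment (C15–C24)**

Step 10
Reactants: 15 ethyl (S)-4-chloro-3-hydroxybutanoate
Product: 16 ethyl (S)-4-azido-3-hydroxybutanoate
Conditions: NaN3, DMF, 90 °C
Reagents that add atoms: sodium azide, [Na+].[N-]=[N+]=[N-]
Why: SN2 displacement of the primary chloride by azide (directly or through the terminal epoxide, attack at CH2 in both cases), so the carbinol configuration is retained.

Step 11
Reactants: 16 ethyl (S)-4-azido-3-hydroxybutanoate
Product: 17 ethyl (S)-4-azido-3-[(tert-butyldimethylsilyl)oxy]butanoate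
Conditions: TBSCl, imidazole, DMF, rt
Reagents that add atoms: tert-butyldimethylsilyl chloride, CC(C)(C)[Si](C)(C)Cl
Why: Standard silylation of the secondary alcohol, which also blocks β-elimination in the aldehyde to come.

Step 12
Reactants: 17 ethyl (S)-4-azido-3-[(tert-butyldimethylsilyl)oxy]butanoate
Product: 18 (S)-4-azido-3-[(tert-butyldimethylsilyl)oxy]butanal
Conditions: i-Bu2AlH (1.1 equiv), CH2Cl2, −78 °C; Rochelle salt work-up; used crude
Reagents that add atoms: none
Why: Partial ester reduction at low temperature, where the aluminium hemiacetal survives until work-up and the azide is not reduced.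

Step 13
Reactants: 18 (S)-4-azido-3-[(tert-butyldimethylsilyl)oxy]butanal; 19 allyl(diisopropylamino)dimethylsilane
Product: 22 (3R,4S,6S)-7-azido-6-[(tert-butyldimethylsilyl)oxy]hept-1-ene-3,4-diol, via silylallylborane 20 (not isolated), via borinate adduct 21 (not isolated)
Conditions: 19, n-BuLi, TMEDA, Et2O, 0 °C; (+)-Ipc2BOMe, −78 °C; BF3·OEt2; 18, −78 °C; then 30% H2O2, KF, KHCO3, THF/MeOH, rt
Reagents that add atoms: hydrogen peroxide, OO
Why: Barrett anti-diol synthesis (asymmetric γ-silylallylboration, then Tamao oxidation): the (E)-γ-silylallylborane adds through a chair transition state to give the anti relationship, the isopinocampheyl groups from (−)-α-pinene select the Re face of the aldehyde (reagent control over the β-silyloxy centre), and the C–Si bond is oxidized with retention.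

Step 14
Reactants: 22 (3R,4S,6S)-7-azido-6-[(tert-butyldimethylsilyl)oxy]hept-1-ene-3,4-diol
Product: 23 (3R,4S,6S)-7-azido-3,4,6-tris[(tert-butyldimethylsilyl)oxy]hept-1-ene
Conditions: TBSOTf (2.5 equiv), 2,6-lutidine, CH2Cl2, 0 °C
Reagents that add atoms: tert-butyldimethylsilyl trifluoromethanesulfonate, CC(C)(C)[Si](C)(C)OS(=O)(=O)C(F)(F)F
Why: Silyl triflate silylation of both hindered secondary hydroxyls, giving one protecting group for the whole triol.

Step 15
Reactants: 24 methyl 4-methoxy-3-oxobutanoate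
Product: 25 methyl (E)-4-methoxy-3-[(trifluoromethanesulfonyl)oxy]but-2-enoate
Conditions: Tf2O, aq. Me4NOH, hexanes, 5–10 °C
Reagents that add atoms: trifluoromethanesulfonic anhydride, O=S(=O)(OS(=O)(=O)C(F)(F)F)C(F)(F)F
Why: Stereoselective O-triflation of a β-keto ester enolate: with the non-coordinating tetramethylammonium counter-ion the open, non-chelated enolate should be trapped as the (E)-enol triflate.

Step 16
Reactants: 23 (3R,4S,6S)-7-azido-3,4,6-tris[(tert-butyldimethylsilyl)oxy]hept-1-ene; 25 methyl (E)-4-methoxy-3-[(trifluoromethanesulfonyl)oxy]but-2-enoate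
Product: 27 methyl (2Z,6R,7S,9S)-10-azido-6,7,9-tris[(tert-butyldimethylsilyl)oxy]-3-(methoxymethyl)dec-2-enoate, via alkylborane 26 (not isolated)
Conditions: 9-BBN, THF, rt; then 25, PdCl2(dppf) (5 mol%), AsPh3 (10 mol%), aq. Cs2CO3, DMF, rt
Reagents that add atoms: none
Why: Hydroboration at the CH2 terminus followed by B-alkyl Suzuki–Miyaura coupling with the activated enol triflate, which proceeds with retention and so fixes the trisubstituted alkene (chain trans to the ester carbon, methoxymethyl cis); the azide should tolerate the hindered dialkylborane at room temperature.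

Step 17
Reactants: 27 methyl (2Z,6R,7S,9S)-10-azido-6,7,9-tris[(tert-butyldimethylsilyl)oxy]-3-(methoxymethyl)dec-2-enoate
Product: 28 (2Z,6R,7S,9S)-10-azido-6,7,9-tris[(tert-butyldimethylsilyl)oxy]-3-(methoxymethyl)dec-2-en-1-ol
Conditions: i-Bu2AlH (2.5 equiv), CH2Cl2, −78 °C
Reagents that add atoms: none
Why: 1,2-Reduction of the unsaturated ester to the allylic alcohol leaves the double-bond geometry and the azide intact at −78 °C.

Step 18
Reactants: 28 (2Z,6R,7S,9S)-10-azido-6,7,9-tris[(tert-butyldimethylsilyl)oxy]-3-(methoxymethyl)dec-2-en-1-ol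
Product: 29 (2Z,6R,7S,9S)-10-azido-6,7,9-tris[(tert-butyldimethylsilyl)oxy]-3-(methoxymethyl)dec-2-enal
Conditions: MnO2 (20 equiv), CH2Cl2, rt
Reagents that add atoms: none
Why: Surface oxidation of the allylic alcohol by MnO2 is selective and mild enough to keep the geometry of the β,β-disubstituted enal.

**Union and endgame**

Step 19
Reactants: 14 methyl (2S,4S,13R)-2,4,13-trimethyl-14-[(1-phenyl-1H-tetrazol-5-yl)sulfonyl]tetradecanoate; 29 (2Z,6R,7S,9S)-10-azido-6,7,9-tris[(tert-butyldimethylsilyl)oxy]-3-(methoxymethyl)dec-2-enal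
Product: 30 methyl (2S,4S,13R,14E,16Z,20R,21S,23S)-24-azido-20,21,23-tris[(tert-butyldimethylsilyl)oxy]-17-(methoxymethyl)-2,4,13-trimethyltetracosa-14,16-dienoate
Conditions: 14, KN(SiMe3)2 (1.1 equiv), DME, −60 °C; then 29, −60 °C → rt
Reagents that add atoms: none
Why: Julia–Kocienski olefination (addition, Smiles rearrangement, loss of SO2 and tetrazolone) should give the (E)-alkene with the potassium counter-ion in DME; the sulfone α-CH2 is deprotonated in preference to the hindered tertiary ester α-CH.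

Step 20
Reactants: 30 methyl (2S,4S,13R,14E,16Z,20R,21S,23S)-24-azido-20,21,23-tris[(tert-butyldimethylsilyl)oxy]-17-(methoxymethyl)-2,4,13-trimethyltetracosa-14,16-dienoate
Product: 32 methyl (2S,4S,13R,14E,16Z,20R,21S,23S)-20,21,23-tris[(tert-butyldimethylsilyl)oxy]-24-formamido-17-(methoxymethyl)-2,4,13-trimethyltetracosa-14,16-dienoate, via primary amine 31 (not isolated)
Conditions: PMe3, THF/H2O, rt; evaporate; then HCO2CH2CF3, THF, rt
Reagents that add atoms: 2,2,2-trifluoroethyl formate, O=COCC(F)(F)F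
Why: Staudinger reduction of the azide (hydrolysis of the iminophosphorane) and chemoselective N-formylation of the primary amine by the activated formate in the same flask.

Step 21
Reactants: 32 methyl (2S,4S,13R,14E,16Z,20R,21S,23S)-20,21,23-tris[(tert-butyldimethylsilyl)oxy]-24-formamido-17-(methoxymethyl)-2,4,13-trimethyltetracosa-14,16-dienoate
Product: 33 methyl (2S,4S,13R,14E,16Z,20R,21S,23S)-20,21,23-tris[(tert-butyldimethylsilyl)oxy]-24-isocyano-17-(methoxymethyl)-2,4,13-trimethyltetracosa-14,16-dienoate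
Conditions: Burgess reagent (2 equiv), CH2Cl2, rt
Reagents that add atoms: none
Why: Dehydration of the formamide to the isocyanide by the Burgess reagent under neutral conditions that spare silyl ethers, diene and ester.

Step 22
Reactants: 33 methyl (2S,4S,13R,14E,16Z,20R,21S,23S)-20,21,23-tris[(tert-butyldimethylsilyl)oxy]-24-isocyano-17-(methoxymethyl)-2,4,13-trimethyltetracosa-14,16-dienoate
Product: 35 (2S,4S,13R,14E,16Z,20R,21S,23S)-20,21,23-tris[(tert-butyldimethylsilyl)oxy]-24-isocyano-17-(methoxymethyl)-2,4,13-trimethyltetracosa-14,16-dienoic acid, via lithium carboxylate 34 (not isolated)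
Conditions: LiOH·H2O, THF/MeOH/H2O, rt; then aq. NaH2PO4 to pH 5–6 at 0 °C, extraction; used at once
Reagents that add atoms: lithium hydroxide, [Li+].[OH-]
Why: Saponification by acyl–oxygen cleavage; the isocyanide is stable to base and meets only a mildly acidic buffer when the acid is liberated.

Step 23
Reactants: 35 (2S,4S,13R,14E,16Z,20R,21S,23S)-20,21,23-tris[(tert-butyldimethylsilyl)oxy]-24-isocyano-17-(methoxymethyl)-2,4,13-trimethyltetracosa-14,16-dienoic acid; 36 butanal
Product: 38 (2S,6S,8S,9R,12Z,14E,16R,25S,27S)-6,8,9-tris[(tert-butyldimethylsilyl)oxy]-12-(methoxymethyl)-16,25,27-trimethyl-2-propyl-1-oxa-4-azacyclooctacosa-12,14-diene-3,28-dione, via macrocyclic imidate 37 (not isolated)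
Conditions: (R)-TRIP (20 mol%), 36 (10 equiv), 4 Å molecular sieves, CH2Cl2, rt; 35 added by syringe pump over 16 h (final 2 mM)
Reagents that add atoms: none
Why: Passerini macrocyclization: in the hydrogen-bonded assembly of the carboxylic acid of 35, butanal and the phosphoric acid, the isocyanide carbon adds to the activated aldehyde carbon (the new C–C bond between the future amide carbonyl and the propyl-bearing carbon) while the tethered carboxylate oxygen captures the developing nitrilium carbon, so the ring exists as soon as this bond is made. This closure gives the 27-membered O-acyl imidate 37 by 27-endo-dig attack of oxygen on the nitrilium carbon, and a Mumm-type 1,4 O→O acyl shift through a five-membered tetrahedral intermediate (5-exo-trig) then expands it to the 28-membered lactone-lactam. The closest known reaction type is the Passerini ring closure of α-isocyano-ω-carboxylic acids with aldehydes to macrocyclic depsipeptides, combined with chiral phosphoric acid catalysis of the classic three-component Passerini reaction. The one new stereocentre, the (S)-configured oxygen-bearing carbon, is set by the catalyst, which should shield one face of the bound butanal; the remote substrate stereocentres are expected to exert little bias. The step needs ring closure over oligomerization, secured by slow addition into dilute solution with excess butanal, and it needs the carboxylate rather than a neighbouring oxygen to trap the nitrilium ion, secured by the silyl ether on the hydroxyl two atoms from nitrogen, which blocks oxazoline formation.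

Step 24
Reactants: 38 (2S,6S,8S,9R,12Z,14E,16R,25S,27S)-6,8,9-tris[(tert-butyldimethylsilyl)oxy]-12-(methoxymethyl)-16,25,27-trimethyl-2-propyl-1-oxa-4-azacyclooctacosa-12,14-diene-3,28-dione
Product: 39 (2S,6S,8S,9R,12Z,14E,16R,25S,27S)-6,8,9-trihydroxy-12-(methoxymethyl)-16,25,27-trimethyl-2-propyl-1-oxa-4-azacyclooctacosa-12,14-diene-3,28-dione (CNP0511044.2)
Conditions: HF·pyridine, pyridine, THF, 0 °C → rt
Reagents that add atoms: none
Why: Fluoride cleavage of the three silyl ethers under buffered, non-basic conditions that avoid migration of the activated α-acyloxy amide ester onto the freed hydroxyls.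

**Compound list**

1 | (S)-3-bromo-2-methylpropan-1-ol | BrC[C@@H](C)CO | starting material
2 | (S)-(3-bromo-2-methylpropoxy)(tert-butyl)dimethylsilane | BrC[C@@H](C)CO[Si](C)(C)C(C)(C)C | intermediate
3 | 1,6-dibromohexane | BrCCCCCCBr | starting material
4 | [(S)-3-[(tert-butyldimethylsilyl)oxy]-2-methylpropyl]magnesium bromide | Br[Mg]C[C@@H](C)CO[Si](C)(C)C(C)(C)C | intermediate
5 | (R)-[(9-bromo-2-methylnonyl)oxy](tert-butyl)dimethylsilane | BrCCCCCCC[C@@H](C)CO[Si](C)(C)C(C)(C)C | intermediate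
6 | meso-(3R,5S)-3,5-dimethyloxane-2,6-dione | O1C(=O)[C@@H](C)C[C@@H](C)C1=O | starting material
7 | (2R,4S)-5-methoxy-2,4-dimethyl-5-oxopentanoic acid | COC(=O)[C@@H](C)C[C@@H](C)C(=O)O | intermediate
8 | methyl (2S,4R)-5-hydroxy-2,4-dimethylpentanoate | COC(=O)[C@@H](C)C[C@@H](C)CO | intermediate
9 | methyl (2S,4R)-5-iodo-2,4-dimethylpentanoate | COC(=O)[C@@H](C)C[C@@H](C)CI | intermediate
10 | [(2R,4S)-5-methoxy-2,4-dimethyl-5-oxopentyl]zinc iodide | COC(=O)[C@@H](C)C[C@@H](C)C[Zn]I | intermediate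
11 | methyl (2S,4S,13R)-14-[(tert-butyldimethylsilyl)oxy]-2,4,13-trimethyltetradecanoate | COC(=O)[C@@H](C)C[C@@H](C)CCCCCCCC[C@@H](C)CO[Si](C)(C)C(C)(C)C | intermediate
12 | methyl (2S,4S,13R)-14-hydroxy-2,4,13-trimethyltetradecanoate | COC(=O)[C@@H](C)C[C@@H](C)CCCCCCCC[C@@H](C)CO | intermediate
13 | methyl (2S,4S,13R)-2,4,13-trimethyl-14-[(1-phenyl-1H-tetrazol-5-yl)sulfanyl]tetradecanoate | COC(=O)[C@@H](C)C[C@@H](C)CCCCCCCC[C@@H](C)CSc1nnnn1-c1ccccc1 | intermediate
14 | methyl (2S,4S,13R)-2,4,13-trimethyl-14-[(1-phenyl-1H-tetrazol-5-yl)sulfonyl]tetradecanoate | COC(=O)[C@@H](C)C[C@@H](C)CCCCCCCC[C@@H](C)CS(=O)(=O)c1nnnn1-c1ccccc1 | intermediate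
15 | ethyl (S)-4-chloro-3-hydroxybutanoate | CCOC(=O)C[C@H](O)CCl | starting material
16 | ethyl (S)-4-azido-3-hydroxybutanoate | CCOC(=O)C[C@H](O)CN=[N+]=[N-] | intermediate
17 | ethyl (S)-4-azido-3-[(tert-butyldimethylsilyl)oxy]butanoate | CCOC(=O)C[C@H](O[Si](C)(C)C(C)(C)C)CN=[N+]=[N-] | intermediate
18 | (S)-4-azido-3-[(tert-butyldimethylsilyl)oxy]butanal | O=CC[C@H](O[Si](C)(C)C(C)(C)C)CN=[N+]=[N-] | intermediate
19 | allyl(diisopropylamino)dimethylsilane | C=CC[Si](C)(C)N(C(C)C)C(C)C | starting material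
20 | B-[(E)-3-[(diisopropylamino)dimethylsilyl]allyl]diisopinocampheylborane (isopinocampheyl groups from (−)-α-pinene) | CC(C)N(C(C)C)[Si](C)(C)/C=C/CB([C@H]1C[C@H]2C[C@@H]([C@@H]1C)C2(C)C)[C@H]1C[C@H]2C[C@@H]([C@@H]1C)C2(C)C | intermediate
21 | O-(diisopinocampheylboryl) derivative of (3R,4S,6S)-7-azido-6-[(tert-butyldimethylsilyl)oxy]-3-[(diisopropylamino)dimethylsilyl]hept-1-en-4-ol | C=C[C@@H]([Si](C)(C)N(C(C)C)C(C)C)[C@@H](OB([C@H]1C[C@H]2C[C@@H]([C@@H]1C)C2(C)C)[C@H]1C[C@H]2C[C@@H]([C@@H]1C)C2(C)C)C[C@H](O[Si](C)(C)C(C)(C)C)CN=[N+]=[N-] | intermediate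
22 | (3R,4S,6S)-7-azido-6-[(tert-butyldimethylsilyl)oxy]hept-1-ene-3,4-diol | C=C[C@@H](O)[C@@H](O)C[C@H](O[Si](C)(C)C(C)(C)C)CN=[N+]=[N-] | intermediate
23 | (3R,4S,6S)-7-azido-3,4,6-tris[(tert-butyldimethylsilyl)oxy]hept-1-ene | C=C[C@@H](O[Si](C)(C)C(C)(C)C)[C@@H](O[Si](C)(C)C(C)(C)C)C[C@H](O[Si](C)(C)C(C)(C)C)CN=[N+]=[N-] | intermediate
24 | methyl 4-methoxy-3-oxobutanoate | COCC(=O)CC(=O)OC | starting material
25 | methyl (E)-4-methoxy-3-[(trifluoromethanesulfonyl)oxy]but-2-enoate | COC/C(=C\C(=O)OC)OS(=O)(=O)C(F)(F)F | intermediate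
26 | B-[(3R,4S,6S)-7-azido-3,4,6-tris[(tert-butyldimethylsilyl)oxy]heptyl]-9-borabicyclo[3.3.1]nonane | C1CCC2CCCC1B2CC[C@@H](O[Si](C)(C)C(C)(C)C)[C@@H](O[Si](C)(C)C(C)(C)C)C[C@H](O[Si](C)(C)C(C)(C)C)CN=[N+]=[N-] | intermediate
27 | methyl (2Z,6R,7S,9S)-10-azido-6,7,9-tris[(tert-butyldimethylsilyl)oxy]-3-(methoxymethyl)dec-2-enoate | COC/C(=C\C(=O)OC)CC[C@@H](O[Si](C)(C)C(C)(C)C)[C@@H](O[Si](C)(C)C(C)(C)C)C[C@H](O[Si](C)(C)C(C)(C)C)CN=[N+]=[N-] | intermediate
28 | (2Z,6R,7S,9S)-10-azido-6,7,9-tris[(tert-butyldimethylsilyl)oxy]-3-(methoxymethyl)dec-2-en-1-ol | COC/C(=C\CO)CC[C@@H](O[Si](C)(C)C(C)(C)C)[C@@H](O[Si](C)(C)C(C)(C)C)C[C@H](O[Si](C)(C)C(C)(C)C)CN=[N+]=[N-] | intermediate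
29 | (2Z,6R,7S,9S)-10-azido-6,7,9-tris[(tert-butyldimethylsilyl)oxy]-3-(methoxymethyl)dec-2-enal | COC/C(=C\C=O)CC[C@@H](O[Si](C)(C)C(C)(C)C)[C@@H](O[Si](C)(C)C(C)(C)C)C[C@H](O[Si](C)(C)C(C)(C)C)CN=[N+]=[N-] | intermediate
30 | methyl (2S,4S,13R,14E,16Z,20R,21S,23S)-24-azido-20,21,23-tris[(tert-butyldimethylsilyl)oxy]-17-(methoxymethyl)-2,4,13-trimethyltetracosa-14,16-dienoate | COC(=O)[C@@H](C)C[C@@H](C)CCCCCCCC[C@@H](C)/C=C/C=C(\COC)CC[C@@H](O[Si](C)(C)C(C)(C)C)[C@@H](O[Si](C)(C)C(C)(C)C)C[C@H](O[Si](C)(C)C(C)(C)C)CN=[N+]=[N-] | intermediate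
31 | methyl (2S,4S,13R,14E,16Z,20R,21S,23S)-24-amino-20,21,23-tris[(tert-butyldimethylsilyl)oxy]-17-(methoxymethyl)-2,4,13-trimethyltetracosa-14,16-dienoate | COC(=O)[C@@H](C)C[C@@H](C)CCCCCCCC[C@@H](C)/C=C/C=C(\COC)CC[C@@H](O[Si](C)(C)C(C)(C)C)[C@@H](O[Si](C)(C)C(C)(C)C)C[C@H](O[Si](C)(C)C(C)(C)C)CN | intermediate
32 | methyl (2S,4S,13R,14E,16Z,20R,21S,23S)-20,21,23-tris[(tert-butyldimethylsilyl)oxy]-24-formamido-17-(methoxymethyl)-2,4,13-trimethyltetracosa-14,16-dienoate | COC(=O)[C@@H](C)C[C@@H](C)CCCCCCCC[C@@H](C)/C=C/C=C(\COC)CC[C@@H](O[Si](C)(C)C(C)(C)C)[C@@H](O[Si](C)(C)C(C)(C)C)C[C@H](O[Si](C)(C)C(C)(C)C)CNC=O | intermediate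
33 | methyl (2S,4S,13R,14E,16Z,20R,21S,23S)-20,21,23-tris[(tert-butyldimethylsilyl)oxy]-24-isocyano-17-(methoxymethyl)-2,4,13-trimethyltetracosa-14,16-dienoate | COC(=O)[C@@H](C)C[C@@H](C)CCCCCCCC[C@@H](C)/C=C/C=C(\COC)CC[C@@H](O[Si](C)(C)C(C)(C)C)[C@@H](O[Si](C)(C)C(C)(C)C)C[C@H](O[Si](C)(C)C(C)(C)C)C[N+]#[C-] | intermediate
34 | lithium (2S,4S,13R,14E,16Z,20R,21S,23S)-20,21,23-tris[(tert-butyldimethylsilyl)oxy]-24-isocyano-17-(methoxymethyl)-2,4,13-trimethyltetracosa-14,16-dienoate | [Li+].[O-]C(=O)[C@@H](C)C[C@@H](C)CCCCCCCC[C@@H](C)/C=C/C=C(\COC)CC[C@@H](O[Si](C)(C)C(C)(C)C)[C@@H](O[Si](C)(C)C(C)(C)C)C[C@H](O[Si](C)(C)C(C)(C)C)C[N+]#[C-] | intermediate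
35 | (2S,4S,13R,14E,16Z,20R,21S,23S)-20,21,23-tris[(tert-butyldimethylsilyl)oxy]-24-isocyano-17-(methoxymethyl)-2,4,13-trimethyltetracosa-14,16-dienoic acid | OC(=O)[C@@H](C)C[C@@H](C)CCCCCCCC[C@@H](C)/C=C/C=C(\COC)CC[C@@H](O[Si](C)(C)C(C)(C)C)[C@@H](O[Si](C)(C)C(C)(C)C)C[C@H](O[Si](C)(C)C(C)(C)C)C[N+]#[C-] | intermediate
36 | butanal | CCCC=O | starting material
37 | 27-membered macrocyclic O-acyl imidate carrying the (S)-1-hydroxybutyl group on the imidate carbon | O1C(=O)[C@@H](C)C[C@@H](C)CCCCCCCC[C@@H](C)/C=C/C=C(\COC)CC[C@@H](O[Si](C)(C)C(C)(C)C)[C@@H](O[Si](C)(C)C(C)(C)C)C[C@H](O[Si](C)(C)C(C)(C)C)CN=C1[C@@H](O)CCC | intermediate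
38 | (2S,6S,8S,9R,12Z,14E,16R,25S,27S)-6,8,9-tris[(tert-butyldimethylsilyl)oxy]-12-(methoxymethyl)-16,25,27-trimethyl-2-propyl-1-oxa-4-azacyclooctacosa-12,14-diene-3,28-dione | CCC[C@@H]1OC(=O)[C@@H](C)C[C@@H](C)CCCCCCCC[C@@H](C)/C=C/C=C(\COC)CC[C@@H](O[Si](C)(C)C(C)(C)C)[C@@H](O[Si](C)(C)C(C)(C)C)C[C@H](O[Si](C)(C)C(C)(C)C)CNC1=O | intermediate
39 | (2S,6S,8S,9R,12Z,14E,16R,25S,27S)-6,8,9-trihydroxy-12-(methoxymethyl)-16,25,27-trimethyl-2-propyl-1-oxa-4-azacyclooctacosa-12,14-diene-3,28-dione | CCC[C@@H]1OC(=O)[C@@H](C)C[C@@H](C)CCCCCCCC[C@@H](C)/C=C/C=C(\COC)CC[C@@H](O)[C@@H](O)C[C@H](O)CNC1=O | target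

**Step count and risks**

Total step count: 24. Longest linear sequence: 14 steps (15 → 39 through steps 10–14 and 16–24).

Steps most likely to fail:

1. Step 23. Oligomerization may outcompete the 28-membered closure at the dilution required, and facial control at butanal may be lost in the macrocyclic transition state. The fallback sets out from 33 and comes back at 38. The isocyano ester 33 is combined with butanal 36 and benzoic acid under the same phosphoric acid at normal concentration, the intermolecular regime in which this catalysis is established, to give the benzoate-protected (S)-2-hydroxypentanamide F1. LiOH cleaves the benzoate and the methyl ester together to the seco hydroxy acid F2. Yamaguchi macrolactonization (2,4,6-trichlorobenzoyl chloride, Et3N, then DMAP, toluene, high dilution) closes the ring at the ester bond and gives 38.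

2. Step 19. E selectivity may erode in the addition of the sulfone anion to a conjugated aldehyde, and enolization of the ester or the enal may compete. The fallback sets out from 12 and 28 and comes back at 30. Alcohol 12 is oxidized with Dess–Martin periodinane to the aldehyde F3. Alcohol 28 is converted with NBS and Me2S (Corey–Kim) into the allylic bromide F4, and Michaelis–Becker reaction with NaP(O)(OEt)2 gives the allylic phosphonate F5. Horner–Wadsworth–Emmons reaction of the anion of F5 with F3 (LiN(SiMe3)2, THF, −78 → 0 °C) gives 30.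

3. Step 6. Zinc insertion or transmetalation may be slow, so that reduction, β-hydride elimination and homocoupling consume the two partners. The fallback sets out from 8 and 5 and comes back at 11. Alcohol 8 is oxidized with Dess–Martin periodinane to the aldehyde F6. Bromide 5 is heated with PPh3 in MeCN to the phosphonium bromide F7. Wittig reaction of its ylide (NaN(SiMe3)2, THF, −78 °C) with F6 gives the (Z)-alkene F8, and hydrogenation (H2, Pd/C, EtOAc) gives 11.

Further compounds
F1 | step 23 | methyl (2S,4S,13R,14E,16Z,20R,21S,23S)-24-[(S)-2-(benzoyloxy)pentanamido]-20,21,23-tris[(tert-butyldimethylsilyl)oxy]-17-(methoxymethyl)-2,4,13-trimethyltetracosa-14,16-dienoate | COC(=O)[C@@H](C)C[C@@H](C)CCCCCCCC[C@@H](C)/C=C/C=C(\COC)CC[C@@H](O[Si](C)(C)C(C)(C)C)[C@@H](O[Si](C)(C)C(C)(C)C)C[C@H](O[Si](C)(C)C(C)(C)C)CNC(=O)[C@H](CCC)OC(=O)c1ccccc1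
F2 | step 23 | (2S,4S,13R,14E,16Z,20R,21S,23S)-20,21,23-tris[(tert-butyldimethylsilyl)oxy]-24-[(S)-2-hydroxypentanamido]-17-(methoxymethyl)-2,4,13-trimethyltetracosa-14,16-dienoic acid | OC(=O)[C@@H](C)C[C@@H](C)CCCCCCCC[C@@H](C)/C=C/C=C(\COC)CC[C@@H](O[Si](C)(C)C(C)(C)C)[C@@H](O[Si](C)(C)C(C)(C)C)C[C@H](O[Si](C)(C)C(C)(C)C)CNC(=O)[C@H](CCC)O
F3 | step 19 | methyl (2S,4S,13R)-2,4,13-trimethyl-14-oxotetradecanoate | COC(=O)[C@@H](C)C[C@@H](C)CCCCCCCC[C@@H](C)C=O
F4 | step 19 | (2Z,6R,7S,9S)-10-azido-1-bromo-6,7,9-tris[(tert-butyldimethylsilyl)oxy]-3-(methoxymethyl)dec-2-ene | COC/C(=C\CBr)CC[C@@H](O[Si](C)(C)C(C)(C)C)[C@@H](O[Si](C)(C)C(C)(C)C)C[C@H](O[Si](C)(C)C(C)(C)C)CN=[N+]=[N-]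
F5 | step 19 | diethyl [(2Z,6R,7S,9S)-10-azido-6,7,9-tris[(tert-butyldimethylsilyl)oxy]-3-(methoxymethyl)dec-2-en-1-yl]phosphonate | COC/C(=C\CP(=O)(OCC)OCC)CC[C@@H](O[Si](C)(C)C(C)(C)C)[C@@H](O[Si](C)(C)C(C)(C)C)C[C@H](O[Si](C)(C)C(C)(C)C)CN=[N+]=[N-]
F6 | step 6 | methyl (2S,4R)-2,4-dimethyl-5-oxopentanoate | COC(=O)[C@@H](C)C[C@@H](C)C=O
F7 | step 6 | [(R)-9-[(tert-butyldimethylsilyl)oxy]-8-methylnonyl]triphenylphosphonium bromide | [Br-].c1ccccc1[P+](c1ccccc1)(c1ccccc1)CCCCCCC[C@@H](C)CO[Si](C)(C)C(C)(C)C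
F8 | step 6 | methyl (2S,4R,5Z,13R)-14-[(tert-butyldimethylsilyl)oxy]-2,4,13-trimethyltetradec-5-enoate | COC(=O)[C@@H](C)C[C@@H](C)/C=C\CCCCCC[C@@H](C)CO[Si](C)(C)C(C)(C)C
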